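## Retrosynthetic overview

1. The 1,1-disubstituted alkene is unveiled last from a ketone (Peterson methylenation). The ketone is kept until then because an acyl group on C1 stops the C1–O bond from ionising while the halogens go in.
2. The trans Br/Cl pair with Cl cis to the C1 hydroxyl comes from a temporary oxygen bridge: transannular bromoetherification of the cyclohexenol, then TiCl4 opening of the tertiary C–O bond with retention through the bromonium ion.
3. Key C–C bond (side chain C4'–C5'): a ketone homoenolate, made by zinc-mediated opening of a cyclopropanol, adds to methacrolein under chiral titanium catalysis and sets the 5'R carbinol.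
4. The cyclopropanol comes from a Kulinkovich reaction on a spiro-dioxolanone, itself the Diels–Alder adduct of isoprene with a lactic-acid-derived 5-methylidene-dioxolanone, which sets C1.
5. Ring order: cyclohexene first (Diels–Alder); cyclopropane made, then opened; oxygen bridge made, then opened.

Assumption (locants): ring and side-chain locants follow the name (1S,3R,4R)-3-bromo-4-chloro-1-[(5R)-5-hydroxy-6-methylhepta-1,6-dien-2-yl]-4-methylcyclohexan-1-ol; side-chain atoms carry a prime.

## Route

Step 1
Reactants: 1 (R)-lactic acid; 2 pivalaldehyde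
Product: 3 (2R,5R)-2-tert-butyl-5-methyl-1,3-dioxolan-4-one
Conditions: p-TsOH (cat.), H2SO4 (cat.), pentane, reflux, Dean–Stark; recrystallise (ether/pentane, −78 °C)
Reagents that add atoms: none
Why: Acid-catalysed acetalisation with azeotropic water removal (Seebach dioxolanone formation) is under thermodynamic control and places tert-butyl cis to methyl, so the lactate centre (5R) dictates the new acetal centre (2R), and the minor trans isomer is removed by crystallisation.

Step 2
Reactants: 3 (2R,5R)-2-tert-butyl-5-methyl-1,3-dioxolan-4-one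
Product: 5 (2R)-2-tert-butyl-5-methylidene-1,3-dioxolan-4-one, via bromide 4 (not isolated)
Conditions: NBS, AIBN (cat.), CCl4, reflux; filter; then DBU, CH2Cl2, 0 °C
Reagents that add atoms: none
Why: Wohl–Ziegler radical bromination at the captodative C5–H and E2 dehydrobromination give the exocyclic enol ester, so C5 becomes planar and the untouched acetal carbon (2R) now carries all the stereochemical information.

Step 3
Reactants: 5 (2R)-2-tert-butyl-5-methylidene-1,3-dioxolan-4-one; 6 isoprene
Product: 7 (2R,5S)-2-tert-butyl-8-methyl-1,3-dioxaspiro[4.5]dec-7-en-4-one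
Conditions: isoprene (5 equiv), BHT (cat.), toluene, 90 °C, sealed tube
Reagents that add atoms: none
Why: Thermal Diels–Alder reaction of an alpha-acyloxyacrylate-type dienophile, in which the dienophile CH2 bonds to the isoprene CH2 next to the methyl-bearing carbon (para regiochemistry) and the diene adds anti to the tert-butyl group, which sets the quaternary carbinol carbon as S (C1 of the target).

Step 4
Reactants: 7 (2R,5S)-2-tert-butyl-8-methyl-1,3-dioxaspiro[4.5]dec-7-en-4-one
Product: 8 1-[(1S)-1-hydroxy-4-methylcyclohex-3-en-1-yl]cyclopropan-1-ol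
Conditions: EtMgBr (4.5 equiv, slow addition), Ti(OiPr)4 (0.3 equiv), THF, 0 °C to rt; aq. NH4Cl
Reagents that add atoms: ethylmagnesium bromide, CC[Mg]Br
Why: Kulinkovich cyclopropanation, in which the titanacyclopropane formed from EtMgBr and Ti(OiPr)4 adds twice to the lactone-type carbonyl, the acylal collapses to free the tertiary alkoxide and pivalaldehyde (scavenged by excess Grignard reagent), and the C1 stereocentre is not touched.

Step 5
Reactants: 8 1-[(1S)-1-hydroxy-4-methylcyclohex-3-en-1-yl]cyclopropan-1-ol; 9 methacrolein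
Product: 11 (4R)-4-hydroxy-1-[(1S)-1-hydroxy-4-methylcyclohex-3-en-1-yl]-5-methylhex-5-en-1-one, via zinc homoenolate 10 (not isolated)
Conditions: Zn(CH2SiMe3)2 (2.2 equiv), toluene–THF, 0 °C to rt; then Ti(OiPr)4 (1.5 equiv), (1S,2S)-1,2-bis(trifluoromethanesulfonamido)cyclohexane (10 mol %), methacrolein (2 equiv), −20 °C; aq. NH4Cl
Reagents that add atoms: none
Why: Proposed new method: double deprotonation by Zn(CH2SiMe3)2 gives a zinc cyclopropoxide that ring-opens (strain release, as known for cyclopropanols with dialkylzincs) to a beta-zincio ketone in which CH2SiMe3 is a non-transferable ligand, and this homoenolate is passed to the chiral bis(sulfonamido)titanium isopropoxide and adds 1,2 to the Re face of methacrolein, setting the carbinol as R under catalyst control; the closest known reactions are the Nakamura–Kuwajima addition of ester homoenolates of zinc and titanium to aldehydes and the Ti(OiPr)4/bis-triflamide-catalysed asymmetric addition of functionalised mixed alkylzincs to enals.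

Step 6
Reactants: 11 (4R)-4-hydroxy-1-[(1S)-1-hydroxy-4-methylcyclohex-3-en-1-yl]-5-methylhex-5-en-1-one
Product: 12 (3R)-6-[(1S)-1-hydroxy-4-methylcyclohex-3-en-1-yl]-2-methyl-6-oxohex-1-en-3-yl acetate
Conditions: Ac2O (1.2 equiv), pyridine, DMAP (cat.), CH2Cl2, 0 °C
Reagents that add atoms: acetic anhydride, CC(=O)OC(C)=O
Why: DMAP-catalysed acylation is selective for the secondary allylic alcohol over the hindered tertiary alpha-ketol hydroxyl, locks the open-chain form (no hemiketal) and protects the allylic alcohol from the electrophilic and Lewis-acidic steps that follow.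

Step 7
Reactants: 12 (3R)-6-[(1S)-1-hydroxy-4-methylcyclohex-3-en-1-yl]-2-methyl-6-oxohex-1-en-3-yl acetate
Product: 13 (3R)-6-[(1S,3R,4R)-3-bromo-4-methyl-7-oxabicyclo[2.2.1]heptan-1-yl]-2-methyl-6-oxohex-1-en-3-yl acetate
Conditions: 2,4,4,6-tetrabromocyclohexa-2,5-dienone (TBCO, 1.05 equiv), CH2Cl2, −20 to 0 °C, dark
Reagents that add atoms: 2,4,4,6-tetrabromocyclohexa-2,5-dien-1-one, O=C1C(Br)=CC(Br)(Br)C=C1Br
Why: Transannular bromoetherification (halocyclisation of the 1,4-cineole type), in which bromonium formation is reversible and only the ion anti to the C1 hydroxyl can be captured, through a boat, at the tertiary Markovnikov carbon, which fixes C4–O cis to C1–O and bromine anti to the bridge (3R,4R) while the electron-poor isopropenyl acetate alkene is spared.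

Step 8
Reactants: 13 (3R)-6-[(1S,3R,4R)-3-bromo-4-methyl-7-oxabicyclo[2.2.1]heptan-1-yl]-2-methyl-6-oxohex-1-en-3-yl acetate
Product: 14 (3R)-6-[(1S,3R,4R)-3-bromo-4-chloro-1-hydroxy-4-methylcyclohexyl]-2-methyl-6-oxohex-1-en-3-yl acetate
Conditions: TiCl4 (2.2 equiv), CH2Cl2, −78 to −40 °C; aq. NaHCO3
Reagents that add atoms: titanium tetrachloride, Cl[Ti](Cl)(Cl)Cl
Why: Lewis-acid ether cleavage with neighbouring-group participation, in which TiCl4 chelated between the ketone and the bridge oxygen ionises the strained tertiary C4–O bond (the acyl group forbids ionisation at C1) with help from the antiperiplanar bromine, and chloride opens the bromonium ion at the tertiary carbon anti to bromine, i.e. with net retention, giving the trans bromochloride with chlorine cis to the C1 hydroxyl.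

Step 9
Reactants: 14 (3R)-6-[(1S,3R,4R)-3-bromo-4-chloro-1-hydroxy-4-methylcyclohexyl]-2-methyl-6-oxohex-1-en-3-yl acetate
Product: 16 (1S,3R,4R)-3-bromo-4-chloro-1-[(5R)-5-hydroxy-6-methylhepta-1,6-dien-2-yl]-4-methylcyclohexan-1-ol, via beta-hydroxysilane 15 (not isolated)
Conditions: Me3SiCH2Li (6 equiv), CeCl3 (6 equiv), THF, −78 to 0 °C; aq. NH4Cl; then HF·pyridine, MeCN, 0 °C
Reagents that add atoms: (trimethylsilyl)methyllithium, [Li]C[Si](C)(C)C
Why: Cerium-mediated Peterson olefination, in which the weakly basic organocerium adds to the hindered, enolisable ketone without E2 or substitution at the halides and removes the acetate by double addition, and HF induces anti elimination of the beta-hydroxysilane to the 1,1-disubstituted alkene without touching any stereocentre.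

## Compound list

1 | (R)-lactic acid | C[C@@H](O)C(=O)O | starting material
2 | pivalaldehyde (2,2-dimethylpropanal) | CC(C)(C)C=O | starting material
3 | (2R,5R)-2-tert-butyl-5-methyl-1,3-dioxolan-4-one | C[C@H]1O[C@@H](C(C)(C)C)OC1=O | intermediate
4 | (2S,5S)-5-bromo-2-tert-butyl-5-methyl-1,3-dioxolan-4-one (not isolated) | C[C@@]1(Br)O[C@@H](C(C)(C)C)OC1=O | intermediate
5 | (2R)-2-tert-butyl-5-methylidene-1,3-dioxolan-4-one | C=C1O[C@@H](C(C)(C)C)OC1=O | intermediate
6 | isoprene | C=CC(C)=C | starting material
7 | (2R,5S)-2-tert-butyl-8-methyl-1,3-dioxaspiro[4.5]dec-7-en-4-one | CC1=CC[C@]2(CC1)O[C@@H](C(C)(C)C)OC2=O | intermediate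
8 | 1-[(1S)-1-hydroxy-4-methylcyclohex-3-en-1-yl]cyclopropan-1-ol | OC1(CC1)[C@]2(O)CCC(C)=CC2 | intermediate
9 | methacrolein | CC(=C)C=O | starting material
10 | zinc homoenolate: Me3SiCH2Zn–CH2CH2C(=O)– on the (1S)-4-methylcyclohex-3-enyl carbon that bears O–ZnCH2SiMe3 (not isolated) | C[Si](C)(C)C[Zn]CCC(=O)[C@]1(O[Zn]C[Si](C)(C)C)CCC(C)=CC1 | intermediate
11 | (4R)-4-hydroxy-1-[(1S)-1-hydroxy-4-methylcyclohex-3-en-1-yl]-5-methylhex-5-en-1-one | C=C(C)[C@H](O)CCC(=O)[C@]1(O)CCC(C)=CC1 | intermediate
12 | (3R)-6-[(1S)-1-hydroxy-4-methylcyclohex-3-en-1-yl]-2-methyl-6-oxohex-1-en-3-yl acetate | C=C(C)[C@H](OC(C)=O)CCC(=O)[C@]1(O)CCC(C)=CC1 | intermediate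
13 | (3R)-6-[(1S,3R,4R)-3-bromo-4-methyl-7-oxabicyclo[2.2.1]heptan-1-yl]-2-methyl-6-oxohex-1-en-3-yl acetate | C=C(C)[C@H](OC(C)=O)CCC(=O)[C@]21CC[C@@](C)(O1)[C@H](Br)C2 | intermediate
14 | (3R)-6-[(1S,3R,4R)-3-bromo-4-chloro-1-hydroxy-4-methylcyclohexyl]-2-methyl-6-oxohex-1-en-3-yl acetate | C=C(C)[C@H](OC(C)=O)CCC(=O)[C@]1(O)CC[C@@](C)(Cl)[C@H](Br)C1 | intermediate
15 | (5R)-2-[(1S,3R,4R)-3-bromo-4-chloro-1-hydroxy-4-methylcyclohexyl]-6-methyl-1-(trimethylsilyl)hept-6-ene-2,5-diol, both epimers at C2 (not isolated) | C=C(C)[C@H](O)CCC(O)(C[Si](C)(C)C)[C@]1(O)CC[C@@](C)(Cl)[C@H](Br)C1 | intermediate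
16 | (1S,3R,4R)-3-bromo-4-chloro-1-[(5R)-5-hydroxy-6-methylhepta-1,6-dien-2-yl]-4-methylcyclohexan-1-ol | C=C(C)[C@H](O)CCC(=C)[C@]1(O)CC[C@@](C)(Cl)[C@H](Br)C1 | target

## Step count and risks

Total steps: 9. Longest linear sequence: 9 steps (compound 1 to compound 16).

Steps most likely to fail:

**Step 5 (homoenolate addition).** The ketone homoenolate may re-close to the cyclopropoxide, enolise and react as an oxyallyl zinc, or add with low enantioselectivity. The fallback sets out from compound 8 and returns at compound 11. The zinc homoenolate (Et2Zn) is acylated with methacryloyl chloride under Pd(PPh3)4 catalysis (known ring-opening cross-coupling of cyclopropanols) to give 1-[(1S)-1-hydroxy-4-methylcyclohex-3-en-1-yl]-5-methylhex-5-ene-1,4-dione F1. The isopropenyl ketone of F1, the less hindered and conjugated carbonyl, is then reduced with the (S)-Me-CBS oxazaborolidine and catecholborane at −78 °C to the R allylic alcohol 11.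

**Step 7 (bromoetherification).** The tertiary hydroxyl is deactivated by the neighbouring ketone and must close a strained 7-oxanorbornane; allylic bromination or capture by the ketone oxygen may compete. The fallback sets out from compound 12 and returns at compound 14, so it also bypasses step 8. Hydroxyl-directed epoxidation (VO(acac)2, t-BuOOH) gives the cis-epoxy alcohol (3R)-6-[(1S,3S,6R)-3-hydroxy-6-methyl-7-oxabicyclo[4.1.0]heptan-3-yl]-2-methyl-6-oxohex-1-en-3-yl acetate F2. Li2NiBr4 in THF opens it by SN2 attack at the secondary carbon to the bromohydrin (3R)-6-[(1S,3R,4R)-3-bromo-1,4-dihydroxy-4-methylcyclohexyl]-2-methyl-6-oxohex-1-en-3-yl acetate F3. Dry HCl in CH2Cl2 at −20 °C then replaces the tertiary hydroxyl by chloride with retention through the bromonium ion, giving 14.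

**Step 8 (ether opening).** Elimination from the bromonium ion, chloride capture at the secondary carbon, or ionisation of the allylic acetate by TiCl4 could erode the yield. The fallback sets out from compound 13 and returns at compound 16. Acylative cleavage (AcCl, ZnCl2 cat., CH2Cl2, 0 °C) activates the bridge oxygen as an acyloxonium ion instead of a titanium chelate and gives (3R)-6-[(1S,3R,4R)-1-acetoxy-3-bromo-4-chloro-4-methylcyclohexyl]-2-methyl-6-oxohex-1-en-3-yl acetate F4. F4 is taken through the conditions of step 9 with extra organocerium, which strips both acetates and methylenates the ketone to give 16.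

## Further compounds

F1 | step 5 | 1-[(1S)-1-hydroxy-4-methylcyclohex-3-en-1-yl]-5-methylhex-5-ene-1,4-dione | C=C(C)C(=O)CCC(=O)[C@]1(O)CCC(C)=CC1
F2 | step 7 | (3R)-6-[(1S,3S,6R)-3-hydroxy-6-methyl-7-oxabicyclo[4.1.0]heptan-3-yl]-2-methyl-6-oxohex-1-en-3-yl acetate | C=C(C)[C@H](OC(C)=O)CCC(=O)[C@]1(O)CC[C@@]2(C)O[C@H]2C1
F3 | step 7 | (3R)-6-[(1S,3R,4R)-3-bromo-1,4-dihydroxy-4-methylcyclohexyl]-2-methyl-6-oxohex-1-en-3-yl acetate | C=C(C)[C@H](OC(C)=O)CCC(=O)[C@]1(O)CC[C@@](C)(O)[C@H](Br)C1
F4 | step 8 | (3R)-6-[(1S,3R,4R)-1-acetoxy-3-bromo-4-chloro-4-methylcyclohexyl]-2-methyl-6-oxohex-1-en-3-yl acetate | C=C(C)[C@H](OC(C)=O)CCC(=O)[C@]1(OC(C)=O)CC[C@@](C)(Cl)[C@H](Br)C1
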